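## Retrosynthetic overview

1. The butenolide is made last: the (5E)-tetronic acid ring is closed at C3–C4 by Dieckmann condensation of an (E)-enol propanoate, itself made from a (2S)-2-methyl aldehyde by a cis-selective Horner–Wadsworth–Emmons olefination. The enol ester geometry becomes that of the exocyclic olefin (side chain cis to C4–OH).
2. The (4E,6E)-diene CH2–CH=CH–C(CH3)=CH–CH2 is cut at its central sp2–sp2 bond into two alkynes: a terminal alkyne carrying the stereocentre (fragment A) and a methyl-capped internal alkyne carrying the 4-(furan-3-ylmethyl)furan-3-yl unit (fragment B). They are joined by titanium-mediated reductive cross-coupling, which unites two alkyne carbons of like polarity and sets both olefin geometries in one operation.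
3. Enabling feature: in the unit CH=CH–C(CH3)=CH each outer diene carbon bears a hydrogen cis to the central bond, as in a protonated metallacyclopentadiene. In addition, the CH2 on C3 of the 3,4-disubstituted furan ring lies two atoms from the alkyne and can be carried as a carbinol; its alkoxide holds titanium and steers bond formation to the CH3-bearing alkyne carbon. This oxygen is removed afterwards (Barton–McCombie).
4. Ring order: both furan rings are bought (3,4-dibromofuran, furan-3-carbaldehyde); the furanone is the only ring formed, in the last step. The stereocentre comes from an Evans propargylation.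

Key step: step 9

Remark: the target SMILES places the side chain of the exocyclic olefin cis to C4 (5E), and the route is built for that isomer; the carbinol carbon of 8, 10, 20 and 21 is used as the racemate because it becomes CH2 in step 11, so 20 and 21 are mixtures of two diastereomers.

## Route

Step 1
Reactants: 1 3,4-dibromofuran; 2 furan-3-carbaldehyde
Product: 4 (4-bromofuran-3-yl)(furan-3-yl)methanol, via (4-bromofuran-3-yl)lithium 3 (not isolated)
Conditions: n-BuLi (1.0 equiv), Et2O, −78 °C; then 2, −78 °C; then H2O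
Reagents that add atoms: none
Why: Mono bromine–lithium exchange is fast at −78 °C, and the 3-furyllithium, kept cold so that it does not isomerise to the 2-lithio species, should add to the aldehyde (organolithium 1,2-addition).

Step 2
Reactants: 4 (4-bromofuran-3-yl)(furan-3-yl)methanol
Product: 5 3-bromo-4-(furan-3-ylmethyl)furan
Conditions: Et3SiH (3 equiv), CF3CO2H, CH2Cl2, −20 °C → 0 °C
Reagents that add atoms: none
Why: Ionic hydrogenation: the doubly furyl-stabilised carbocation should be trapped by hydride from the silane before it can alkylate a furan ring.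

Step 3
Reactants: 5 3-bromo-4-(furan-3-ylmethyl)furan
Product: 7 4-(furan-3-ylmethyl)furan-3-carbaldehyde, via [4-(furan-3-ylmethyl)furan-3-yl]lithium 6 (not isolated)
Conditions: n-BuLi (1.05 equiv), Et2O, −78 °C; then DMF, −78 °C → 0 °C; then H2O
Reagents that add atoms: N,N-dimethylformamide, CN(C)C=O
Why: Bromine–lithium exchange followed by formylation of the aryllithium with DMF (Bouveault aldehyde synthesis) should be faster at −78 °C than proton transfer from the difurylmethane CH2.

Step 4
Reactants: 7 4-(furan-3-ylmethyl)furan-3-carbaldehyde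
Product: 8 rac-1-[4-(furan-3-ylmethyl)furan-3-yl]but-3-yn-1-ol
Conditions: propargyl bromide (1.5 equiv), Zn dust, THF, 0 °C → rt; then H2O
Reagents that add atoms: propargyl bromide (3-bromoprop-1-yne), C#CCBr
Why: Barbier propargylation: the allenylzinc bromide formed in the flask reacts through its γ-carbon (SE2′) and should therefore give the homopropargylic and not the allenic alcohol.

Step 5
Reactants: 8 rac-1-[4-(furan-3-ylmethyl)furan-3-yl]but-3-yn-1-ol
Product: 10 rac-1-[4-(furan-3-ylmethyl)furan-3-yl]pent-3-yn-1-ol, via dilithium alkynide alkoxide 9 (not isolated)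
Conditions: LiNH2 (2.0 equiv), liquid NH3–THF, −33 °C; then MeI (1.0 equiv); then H2O
Reagents that add atoms: iodomethane, CI
Why: Acetylide alkylation: in the dianion the acetylide carbon is far more nucleophilic toward MeI than the lithium alkoxide, so C-methylation should be selective.

Step 6
Reactants: 11 (4R)-4-benzyl-3-propanoyl-1,3-oxazolidin-2-one
Product: 13 (4R)-4-benzyl-3-[(2S)-2-methylpent-4-ynoyl]-1,3-oxazolidin-2-one, via sodium Z-enolate 12 (not isolated)
Conditions: NaHMDS (1.1 equiv), THF, −78 °C; then propargyl bromide (3 equiv), −78 °C → −45 °C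
Reagents that add atoms: propargyl bromide (3-bromoprop-1-yne), C#CCBr
Why: Evans alkylation: the chelated Z-enolate should be alkylated on the face opposite the benzyl group of the (4R)-auxiliary, which sets the (2S) centre.

Step 7
Reactants: 13 (4R)-4-benzyl-3-[(2S)-2-methylpent-4-ynoyl]-1,3-oxazolidin-2-one
Product: 14 (2S)-2-methylpent-4-yn-1-ol
Conditions: LiBH4, H2O (1 equiv), Et2O, 0 °C
Reagents that add atoms: none
Why: Reductive cleavage of the N-acyloxazolidinone: borohydride attacks the exocyclic carbonyl and should release the auxiliary without touching the α-stereocentre.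

Step 8
Reactants: 14 (2S)-2-methylpent-4-yn-1-ol
Product: 15 tert-butyl(dimethyl){[(2S)-2-methylpent-4-yn-1-yl]oxy}silane
Conditions: TBSCl, imidazole, CH2Cl2, 0 °C → rt
Reagents that add atoms: tert-butyldimethylsilyl chloride, CC(C)(C)[Si](C)(C)Cl
Why: Silylation of the primary alcohol gives an ether that is inert to organotitanium, tin hydride and mild base.

Step 9
Reactants: 10 rac-1-[4-(furan-3-ylmethyl)furan-3-yl]pent-3-yn-1-ol; 15 tert-butyl(dimethyl){[(2S)-2-methylpent-4-yn-1-yl]oxy}silane
Product: 20 (3E,5E,8S)-9-{[tert-butyl(dimethyl)silyl]oxy}-1-[4-(furan-3-ylmethyl)furan-3-yl]-4,8-dimethylnona-3,5-dien-1-ol, via lithium alkoxide 16 (not isolated), via triisopropoxytitanium alkoxide 17 (not isolated), via titanacyclopropene 18 (not isolated), via titanacyclopentadiene 19 (not isolated)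
Conditions: 10, n-BuLi (1.0 equiv), toluene, −78 °C; ClTi(OiPr)3 (1.0 equiv); c-C5H9MgCl (2.0 equiv), −78 °C → −30 °C; then 15 (1.5 equiv), −78 °C → −30 °C; then H2O
Reagents that add atoms: none
Why: The lithium alkoxide of 10 exchanges onto ClTi(OiPr)3, and two equivalents of c-C5H9MgCl reduce this titanium centre (β-hydride elimination of the dicyclopentyl species) to a divalent titanium–cyclopentene complex that exchanges the olefin for the tethered alkyne, giving titanacyclopropene 18 held in a five-membered Ti–O chelate. The terminal alkyne 15 then inserts into a Ti–C(sp2) bond by syn-carbometalation and closes titanacyclopentadiene 19 at the new C(sp2)–C(sp2) bond; this metallacycle is the only ring closed (ring expansion of the metallacyclopropene by migratory insertion) and it is opened again when water cleaves both Ti–C bonds with retention. The closest known reaction type is the titanium alkoxide-mediated reductive cross-coupling of a preformed internal-alkyne complex with a terminal alkyne, together with alkoxide-directed alkyne–alkyne coupling. No stereocentre is formed, but both olefin geometries are: each new vinylic hydrogen replaces titanium cis to the central bond, so the (E,E)-diene follows from the mechanism. Three selectivities are needed: cross- over homo-coupling, secured by complexing the internal alkyne before the terminal alkyne is added; bond formation at the methyl-bearing carbon of 10, secured because the tethered alkoxide can stay on titanium only if the carbon next to the tether remains titanium-bound and because that side is β-branched; and bond formation at the terminal CH of 15, secured by its substituent preferring the position next to titanium. The (S) centre and the silyl ether of 15 are spectators.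

Step 10
Reactants: 20 (3E,5E,8S)-9-{[tert-butyl(dimethyl)silyl]oxy}-1-[4-(furan-3-ylmethyl)furan-3-yl]-4,8-dimethylnona-3,5-dien-1-ol
Product: 21 O-[(3E,5E,8S)-9-{[tert-butyl(dimethyl)silyl]oxy}-1-[4-(furan-3-ylmethyl)furan-3-yl]-4,8-dimethylnona-3,5-dien-1-yl] 1H-imidazole-1-carbothioate
Conditions: 1,1′-thiocarbonyldiimidazole (1.5 equiv), DMAP (cat.), CH2Cl2, rt
Reagents that add atoms: 1,1′-thiocarbonyldiimidazole, S=C(n1ccnc1)n1ccnc1
Why: Thioacylation of the secondary alcohol under neutral conditions should give the radical precursor without ionising the furyl carbinol.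

Step 11
Reactants: 21 O-[(3E,5E,8S)-9-{[tert-butyl(dimethyl)silyl]oxy}-1-[4-(furan-3-ylmethyl)furan-3-yl]-4,8-dimethylnona-3,5-dien-1-yl] 1H-imidazole-1-carbothioate
Product: 22 tert-butyl({(2S,4E,6E)-9-[4-(furan-3-ylmethyl)furan-3-yl]-2,6-dimethylnona-4,6-dien-1-yl}oxy)dimethylsilane
Conditions: Bu3SnH (1.5 equiv), Et3B (0.2 equiv), air, toluene, rt
Reagents that add atoms: none
Why: Barton–McCombie deoxygenation: the furyl-stabilised secondary radical should take hydrogen from the stannane faster than it closes reversibly onto the homoallylic diene, and room-temperature initiation avoids thermal elimination of the thiocarbonyl ester.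

Step 12
Reactants: 22 tert-butyl({(2S,4E,6E)-9-[4-(furan-3-ylmethyl)furan-3-yl]-2,6-dimethylnona-4,6-dien-1-yl}oxy)dimethylsilane
Product: 23 (2S,4E,6E)-9-[4-(furan-3-ylmethyl)furan-3-yl]-2,6-dimethylnona-4,6-dien-1-ol
Conditions: TBAF (1.2 equiv), THF, 0 °C → rt
Reagents that add atoms: none
Why: Fluoride cleavage of the silyl ether leaves the diene and both furans untouched.

Step 13
Reactants: 23 (2S,4E,6E)-9-[4-(furan-3-ylmethyl)furan-3-yl]-2,6-dimethylnona-4,6-dien-1-ol
Product: 24 (2S,4E,6E)-9-[4-(furan-3-ylmethyl)furan-3-yl]-2,6-dimethylnona-4,6-dienal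
Conditions: Dess–Martin periodinane (1.3 equiv), CH2Cl2, 0 °C → rt
Reagents that add atoms: none
Why: Dess–Martin oxidation is nearly neutral and should give the α-branched aldehyde without epimerisation; it is used at once.

Step 14
Reactants: 25 methyl 2-[bis(2,2,2-trifluoroethoxy)phosphoryl]acetate
Product: 26 methyl 2-[bis(2,2,2-trifluoroethoxy)phosphoryl]-2-diazoacetate
Conditions: 4-acetamidobenzenesulfonyl azide (1.2 equiv), DBU (1.3 equiv), MeCN, 0 °C → rt
Reagents that add atoms: 4-acetamidobenzenesulfonyl azide, CC(=O)Nc1ccc(cc1)S(=O)(=O)N=[N+]=[N-]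
Why: Regitz diazo transfer to the acidic CH2 of the phosphonoacetate.

Step 15
Reactants: 26 methyl 2-[bis(2,2,2-trifluoroethoxy)phosphoryl]-2-diazoacetate
Product: 27 rac-methyl 2-[bis(2,2,2-trifluoroethoxy)phosphoryl]-2-(propanoyloxy)acetate
Conditions: propanoic acid (1.5 equiv), Rh2(OAc)4 (1 mol %), toluene, 80 °C
Reagents that add atoms: propanoic acid, CCC(=O)O
Why: Rhodium-carbenoid O–H insertion into a carboxylic acid is the usual entry to 2-acyloxy phosphonoacetates.

Step 16
Reactants: 24 (2S,4E,6E)-9-[4-(furan-3-ylmethyl)furan-3-yl]-2,6-dimethylnona-4,6-dienal; 27 rac-methyl 2-[bis(2,2,2-trifluoroethoxy)phosphoryl]-2-(propanoyloxy)acetate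
Product: 29 methyl (2E,4S,6E,8E)-11-[4-(furan-3-ylmethyl)furan-3-yl]-4,8-dimethyl-2-(propanoyloxy)undeca-2,6,8-trienoate, via potassium phosphonate carbanion 28 (not isolated)
Conditions: 27 (1.2 equiv), KHMDS (1.15 equiv), 18-crown-6 (5 equiv), THF, −78 °C; then 24, −78 °C
Reagents that add atoms: none
Why: Proposed new method: the electron-poor trifluoroethyl phosphonate should make collapse of the kinetically formed adduct faster than its reversal, so the aldehyde substituent should end cis to the ester (2E), as in the Still–Gennari olefination and its 2-bromo variant, which are the closest known reaction types, whereas a 2-acyloxy group is known in Horner–Wadsworth–Emmons reagents only with ordinary dialkyl phosphonates; the (2S) centre of 24 should not epimerise at −78 °C.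

Step 17
Reactants: 29 methyl (2E,4S,6E,8E)-11-[4-(furan-3-ylmethyl)furan-3-yl]-4,8-dimethyl-2-(propanoyloxy)undeca-2,6,8-trienoate
Product: 31 (5E)-5-{(2S,4E,6E)-9-[4-(furan-3-ylmethyl)furan-3-yl]-2,6-dimethylnona-4,6-dien-1-ylidene}-4-hydroxy-3-methylfuran-2(5H)-one, via lithium tetronate 30 (not isolated)
Conditions: LiHMDS (2.0 equiv), THF, −78 °C → −30 °C; then aqueous HCl (0.5 M), 0 °C
Reagents that add atoms: none
Why: Dieckmann condensation: the propanoate enolate attacks the neighbouring methyl ester (5-exo-trig) and closes the furan-2,4-dione, which is drained to the tetronate; the enol ester C=C takes no part, so its geometry should be carried into the exocyclic olefin.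

## Compound list

1 | 3,4-dibromofuran | Brc1cocc1Br | starting material
2 | furan-3-carbaldehyde | O=Cc1ccoc1 | starting material
3 | (4-bromofuran-3-yl)lithium | [Li]c1cocc1Br | intermediate
4 | (4-bromofuran-3-yl)(furan-3-yl)methanol | OC(c1ccoc1)c1cocc1Br | intermediate
5 | 3-bromo-4-(furan-3-ylmethyl)furan | Brc1cocc1Cc1ccoc1 | intermediate
6 | [4-(furan-3-ylmethyl)furan-3-yl]lithium | [Li]c1cocc1Cc1ccoc1 | intermediate
7 | 4-(furan-3-ylmethyl)furan-3-carbaldehyde | O=Cc1cocc1Cc1ccoc1 | intermediate
8 | rac-1-[4-(furan-3-ylmethyl)furan-3-yl]but-3-yn-1-ol | C#CCC(O)c1cocc1Cc1ccoc1 | intermediate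
9 | dilithium alkynide alkoxide of 8 | [Li+].[Li+].[C-]#CCC([O-])c1cocc1Cc1ccoc1 | intermediate
10 | rac-1-[4-(furan-3-ylmethyl)furan-3-yl]pent-3-yn-1-ol | CC#CCC(O)c1cocc1Cc1ccoc1 | intermediate
11 | (4R)-4-benzyl-3-propanoyl-1,3-oxazolidin-2-one | CCC(=O)N1[C@H](Cc2ccccc2)COC1=O | starting material
12 | sodium (Z)-enolate of 11 | C/C=C(\[O-])N1[C@H](Cc2ccccc2)COC1=O.[Na+] | intermediate
13 | (4R)-4-benzyl-3-[(2S)-2-methylpent-4-ynoyl]-1,3-oxazolidin-2-one | C#CC[C@H](C)C(=O)N1[C@H](Cc2ccccc2)COC1=O | intermediate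
14 | (2S)-2-methylpent-4-yn-1-ol | OC[C@@H](C)CC#C | intermediate
15 | tert-butyl(dimethyl){[(2S)-2-methylpent-4-yn-1-yl]oxy}silane | CC(C)(C)[Si](C)(C)OC[C@@H](C)CC#C | intermediate
16 | lithium alkoxide of 10 | CC#CCC([O-])c1cocc1Cc1ccoc1.[Li+] | intermediate
17 | triisopropoxytitanium alkoxide of 10 | CC#CCC(O[Ti](OC(C)C)(OC(C)C)OC(C)C)c1cocc1Cc1ccoc1 | intermediate
18 | chelated titanacyclopropene (isopropoxy, tethered alkoxide) from 17 | CC1=C2CC(c3cocc3Cc3ccoc3)O[Ti]12OC(C)C | intermediate
19 | titanacyclopentadiene from 18 and 15 | CC1=C2CC(c3cocc3Cc3ccoc3)O[Ti]2(OC(C)C)C(C[C@H](C)CO[Si](C)(C)C(C)(C)C)=C1 | intermediate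
20 | (3E,5E,8S)-9-{[tert-butyl(dimethyl)silyl]oxy}-1-[4-(furan-3-ylmethyl)furan-3-yl]-4,8-dimethylnona-3,5-dien-1-ol | CC(C)(C)[Si](C)(C)OC[C@@H](C)C/C=C/C(C)=C/CC(O)c1cocc1Cc1ccoc1 | intermediate
21 | O-[(3E,5E,8S)-9-{[tert-butyl(dimethyl)silyl]oxy}-1-[4-(furan-3-ylmethyl)furan-3-yl]-4,8-dimethylnona-3,5-dien-1-yl] 1H-imidazole-1-carbothioate | CC(C)(C)[Si](C)(C)OC[C@@H](C)C/C=C/C(C)=C/CC(OC(=S)n1ccnc1)c1cocc1Cc1ccoc1 | intermediate
22 | tert-butyl({(2S,4E,6E)-9-[4-(furan-3-ylmethyl)furan-3-yl]-2,6-dimethylnona-4,6-dien-1-yl}oxy)dimethylsilane | CC(C)(C)[Si](C)(C)OC[C@@H](C)C/C=C/C(C)=C/CCc1cocc1Cc1ccoc1 | intermediate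
23 | (2S,4E,6E)-9-[4-(furan-3-ylmethyl)furan-3-yl]-2,6-dimethylnona-4,6-dien-1-ol | OC[C@@H](C)C/C=C/C(C)=C/CCc1cocc1Cc1ccoc1 | intermediate
24 | (2S,4E,6E)-9-[4-(furan-3-ylmethyl)furan-3-yl]-2,6-dimethylnona-4,6-dienal | O=C[C@@H](C)C/C=C/C(C)=C/CCc1cocc1Cc1ccoc1 | intermediate
25 | methyl 2-[bis(2,2,2-trifluoroethoxy)phosphoryl]acetate | COC(=O)CP(=O)(OCC(F)(F)F)OCC(F)(F)F | starting material
26 | methyl 2-[bis(2,2,2-trifluoroethoxy)phosphoryl]-2-diazoacetate | COC(=O)C(=[N+]=[N-])P(=O)(OCC(F)(F)F)OCC(F)(F)F | intermediate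
27 | rac-methyl 2-[bis(2,2,2-trifluoroethoxy)phosphoryl]-2-(propanoyloxy)acetate | CCC(=O)OC(C(=O)OC)P(=O)(OCC(F)(F)F)OCC(F)(F)F | intermediate
28 | potassium salt of the carbanion of 27 | CCC(=O)O[C-](C(=O)OC)P(=O)(OCC(F)(F)F)OCC(F)(F)F.[K+] | intermediate
29 | methyl (2E,4S,6E,8E)-11-[4-(furan-3-ylmethyl)furan-3-yl]-4,8-dimethyl-2-(propanoyloxy)undeca-2,6,8-trienoate | COC(=O)/C(OC(=O)CC)=C\[C@@H](C)C/C=C/C(C)=C/CCc1cocc1Cc1ccoc1 | intermediate
30 | lithium tetronate of 31 | CC1=C([O-])/C(=C\[C@@H](C)C/C=C/C(C)=C/CCc2cocc2Cc2ccoc2)OC1=O.[Li+] | intermediate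
31 | (5E)-5-{(2S,4E,6E)-9-[4-(furan-3-ylmethyl)furan-3-yl]-2,6-dimethylnona-4,6-dien-1-ylidene}-4-hydroxy-3-methylfuran-2(5H)-one | CC1=C(O)/C(=C\[C@@H](C)C/C=C/C(C)=C/CCc2cocc2Cc2ccoc2)OC1=O | target

## Step count and risks

Total step count: 17. Longest linear sequence: 12 steps (steps 1–5, 9–13, 16, 17).

Steps most likely to fail:

1. Step 16 (Proposed new method). The olefination may lose geometric control if the adduct equilibrates before elimination, giving the enol ester with the chain cis to the acyloxy group, or the phosphonate anion may transfer its acyl group. The fallback sets out from 24 (with 25 as reagent source) and comes back at 31, fixing the geometry by known stereoretentive chemistry. Compound 25 would be deprotonated (NaH, THF, 0 °C) and brominated with N-bromosuccinimide to methyl 2-bromo-2-[bis(2,2,2-trifluoroethoxy)phosphoryl]acetate F1, a reagent of established selectivity for (E)-2-bromo-2-enoates. Its reaction with 24 (t-BuOK, 18-crown-6, THF, −78 °C) would give methyl (2E,4S,6E,8E)-2-bromo-11-[4-(furan-3-ylmethyl)furan-3-yl]-4,8-dimethylundeca-2,6,8-trienoate F2. Saponification (LiOH, THF–H2O, 0 °C) would give (2E,4S,6E,8E)-2-bromo-11-[4-(furan-3-ylmethyl)furan-3-yl]-4,8-dimethylundeca-2,6,8-trienoic acid F3. Activation with 1,1′-carbonyldiimidazole and C-acylation of the magnesium salt of ethyl hydrogen methylmalonate (MgCl2, Et3N, THF), with loss of CO2, would give ethyl (4E,6S,8E,10E)-4-bromo-13-[4-(furan-3-ylmethyl)furan-3-yl]-2,6,10-trimethyl-3-oxotrideca-4,8,10-trienoate F4. Ester hydrolysis with Me3SnOH (1,2-dichloroethane, 60 °C) would give (4E,6S,8E,10E)-4-bromo-13-[4-(furan-3-ylmethyl)furan-3-yl]-2,6,10-trimethyl-3-oxotrideca-4,8,10-trienoic acid F5. Copper-catalysed intramolecular O-vinylation of its carboxylate by the vinyl bromide (CuI, trans-N,N′-dimethylcyclohexane-1,2-diamine, Cs2CO3, THF, 60 °C), a ring closure that proceeds with retention at the olefin, would then give 31 directly and also replace step 17.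

2. Step 9 (key step). The terminal alkyne may insert into the Ti–C bond next to the tether if the alkoxide is not held on the same titanium, giving the regioisomeric diene; the terminal alkyne may also homodimerise or protonate a Ti–C bond. The fallback sets out from 10 and 15 and comes back at 22 by hydrometalation and cross-coupling. Compound 10 would be deoxygenated first (1,1′-thiocarbonyldiimidazole; then Bu3SnH, Et3B, air) through rac-O-{1-[4-(furan-3-ylmethyl)furan-3-yl]pent-3-yn-1-yl} 1H-imidazole-1-carbothioate F6 to 3-(furan-3-ylmethyl)-4-(pent-3-yn-1-yl)furan F7. Hydrozirconation with excess Cp2Zr(H)Cl (THF, 50 °C), under which the adduct equilibrates to the isomer with zirconium beside the methyl group, would give chlorobis(cyclopentadienyl){(2E)-5-[4-(furan-3-ylmethyl)furan-3-yl]pent-2-en-2-yl}zirconium F8, and iodine would convert it to 3-(furan-3-ylmethyl)-4-[(3E)-4-iodopent-3-en-1-yl]furan F9. Compound 15 with pinacolborane and catalytic Cp2Zr(H)Cl would give tert-butyl(dimethyl){[(2S,4E)-2-methyl-5-(4,4,5,5-tetramethyl-1,3,2-dioxaborolan-2-yl)pent-4-en-1-yl]oxy}silane F10. Suzuki–Miyaura coupling of F9 and F10 (Pd(PPh3)4, aqueous NaOH, THF) would give 22 with both geometries retained, so that steps 10 and 11 are no longer needed.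

3. Step 11. The homoallylic furylmethyl radical may rearrange through a cyclopropylcarbinyl radical, the thiocarbonyl ester may undergo syn-elimination to a conjugated triene, or stannyl radicals may add to the diene and scramble its geometry. The fallback sets out from 20 and comes back at 22 without a thiocarbonyl ester or tin. Mitsunobu displacement of the carbinol with 2-nitrobenzenesulfonylhydrazide (PPh3, diethyl azodicarboxylate, THF, −30 °C) would give N-[(3E,5E,8S)-9-{[tert-butyl(dimethyl)silyl]oxy}-1-[4-(furan-3-ylmethyl)furan-3-yl]-4,8-dimethylnona-3,5-dien-1-yl]-2-nitrobenzenesulfonohydrazide F11. On warming to room temperature this would lose the sulfinic acid to give the monoalkyl diazene [(3E,5E,8S)-9-{[tert-butyl(dimethyl)silyl]oxy}-1-[4-(furan-3-ylmethyl)furan-3-yl]-4,8-dimethylnona-3,5-dien-1-yl]diazene F12, which would extrude dinitrogen to give 22.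

Further compounds
F1 | step 16 | methyl 2-bromo-2-[bis(2,2,2-trifluoroethoxy)phosphoryl]acetate | COC(=O)C(Br)P(=O)(OCC(F)(F)F)OCC(F)(F)F
F2 | step 16 | methyl (2E,4S,6E,8E)-2-bromo-11-[4-(furan-3-ylmethyl)furan-3-yl]-4,8-dimethylundeca-2,6,8-trienoate | COC(=O)/C(Br)=C\[C@@H](C)C/C=C/C(C)=C/CCc1cocc1Cc1ccoc1
F3 | step 16 | (2E,4S,6E,8E)-2-bromo-11-[4-(furan-3-ylmethyl)furan-3-yl]-4,8-dimethylundeca-2,6,8-trienoic acid | OC(=O)/C(Br)=C\[C@@H](C)C/C=C/C(C)=C/CCc1cocc1Cc1ccoc1
F4 | step 16 | ethyl (4E,6S,8E,10E)-4-bromo-13-[4-(furan-3-ylmethyl)furan-3-yl]-2,6,10-trimethyl-3-oxotrideca-4,8,10-trienoate | CCOC(=O)C(C)C(=O)/C(Br)=C\[C@@H](C)C/C=C/C(C)=C/CCc1cocc1Cc1ccoc1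
F5 | step 16 | (4E,6S,8E,10E)-4-bromo-13-[4-(furan-3-ylmethyl)furan-3-yl]-2,6,10-trimethyl-3-oxotrideca-4,8,10-trienoic acid | OC(=O)C(C)C(=O)/C(Br)=C\[C@@H](C)C/C=C/C(C)=C/CCc1cocc1Cc1ccoc1
F6 | step 9 | rac-O-{1-[4-(furan-3-ylmethyl)furan-3-yl]pent-3-yn-1-yl} 1H-imidazole-1-carbothioate | CC#CCC(OC(=S)n1ccnc1)c1cocc1Cc1ccoc1
F7 | step 9 | 3-(furan-3-ylmethyl)-4-(pent-3-yn-1-yl)furan | CC#CCCc1cocc1Cc1ccoc1
F8 | step 9 | chlorobis(cyclopentadienyl){(2E)-5-[4-(furan-3-ylmethyl)furan-3-yl]pent-2-en-2-yl}zirconium | C/C(=C\CCc1cocc1Cc1ccoc1)[Zr](Cl)(C1C=CC=C1)C1C=CC=C1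
F9 | step 9 | 3-(furan-3-ylmethyl)-4-[(3E)-4-iodopent-3-en-1-yl]furan | C/C(I)=C\CCc1cocc1Cc1ccoc1
F10 | step 9 | tert-butyl(dimethyl){[(2S,4E)-2-methyl-5-(4,4,5,5-tetramethyl-1,3,2-dioxaborolan-2-yl)pent-4-en-1-yl]oxy}silane | CC(C)(C)[Si](C)(C)OC[C@@H](C)C/C=C/B1OC(C)(C)C(C)(C)O1
F11 | step 11 | N-[(3E,5E,8S)-9-{[tert-butyl(dimethyl)silyl]oxy}-1-[4-(furan-3-ylmethyl)furan-3-yl]-4,8-dimethylnona-3,5-dien-1-yl]-2-nitrobenzenesulfonohydrazide | CC(C)(C)[Si](C)(C)OC[C@@H](C)C/C=C/C(C)=C/CC(N(N)S(=O)(=O)c1ccccc1[N+](=O)[O-])c1cocc1Cc1ccoc1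
F12 | step 11 | [(3E,5E,8S)-9-{[tert-butyl(dimethyl)silyl]oxy}-1-[4-(furan-3-ylmethyl)furan-3-yl]-4,8-dimethylnona-3,5-dien-1-yl]diazene | CC(C)(C)[Si](C)(C)OC[C@@H](C)C/C=C/C(C)=C/CC(N=N)c1cocc1Cc1ccoc1
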